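**Strategy.** The plan rests on one disconnection: the sp3–sp2 bond between the CH2 two carbons away from the isopropenyl-bearing stereocentre and the α-carbon of the (Z)-2-alkylidene acid whose alkylidene arm ends in the furan ring. Both carbons are handled as electrophiles: the CH2 as the carboxyl terminus of a limonene-derived C23 acid (N-hydroxyphthalimide ester), the α-carbon as a stereodefined C10 α-iodo enoate. A nickel-electrocatalytic decarboxylative alkenylation joins them in one operation, expelling CO2 and transferring the alkene geometry by retention. The step exploits the fact that this junction is an α-alkylated acrylate carbon next to an unbranched CH2, so a primary radical and an alkenylnickel suffice.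

Key step: step 10

Assumption: (+)-limonene 1,2-oxide (cis/trans mixture from (R)-limonene), 3-(bromomethyl)furan and propyne are taken as commercial; the epoxide mixture is acceptable because both epoxide carbons become carbonyl groups, and the (R) centre of limonene maps directly onto the (R) centre of the target.

**Step 1**
Reactants: 1 3-(bromomethyl)furan; 2 propyne
Product: 5 methyl 5-(furan-3-yl)pent-2-ynoate, via dilithiopropyne 3 (not isolated), via lithium acetylide 4 (not isolated)
Conditions: 2, n-BuLi (2 equiv), TMEDA, Et2O/hexane, −78 → 0 °C; 1, −78 → 0 °C; then ClCO2Me, −78 °C → rt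
Reagents that add atoms: methyl chloroformate, COC(=O)Cl
Why: Twofold deprotonation of propyne gives the propargylic/acetylenic dianion, whose more nucleophilic sp3 carbon is alkylated (SN2) by the furylmethyl bromide, and the remaining lithium acetylide is then C-acylated by the chloroformate (dianion alkylation followed by acetylide acylation).

**Step 2**
Reactants: 5 methyl 5-(furan-3-yl)pent-2-ynoate
Product: 7 methyl (E)-5-(furan-3-yl)-2-iodopent-2-enoate, via stannyl enoate 6 (not isolated)
Conditions: Bu3SnH, Pd(PPh3)4 (2 mol%), THF, 0 °C → rt; then I2, CH2Cl2, 0 °C, dark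
Reagents that add atoms: iodine, II
Why: Zerovalent-palladium-catalysed hydrostannation of a 2-ynoate adds H and Sn syn with tin on the α-carbon, and iododestannylation proceeds with retention, so the ester and the CH2CH2-furyl chain end up cis.

**Step 3**
Reactants: 8 (4R)-limonene 1,2-oxide (cis/trans mixture)
Product: 10 (3R)-6-oxo-3-(prop-1-en-2-yl)heptanal, via limonene-1,2-diol 9 (not isolated)
Conditions: H5IO6, THF/H2O, 0 °C → rt
Reagents that add atoms: water, O
Why: Acid-promoted epoxide hydrolysis followed in the same flask by periodate glycol cleavage (Malaprade reaction) opens the ring at the former C1–C2 bond; both epoxide diastereomers converge and the stereocentre is not involved.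

**Step 4**
Reactants: 10 (3R)-6-oxo-3-(prop-1-en-2-yl)heptanal
Product: 11 (5R)-7-hydroxy-8-methyl-5-(prop-1-en-2-yl)non-8-en-2-one (both C7 epimers)
Conditions: isopropenylmagnesium bromide (1.05 equiv, slow addition), THF, −78 °C; aq. NH4Cl
Reagents that add atoms: isopropenylmagnesium bromide, C=C(C)[Mg]Br
Why: Grignard addition, in which the aldehyde reacts far faster than the methyl ketone at −78 °C with one equivalent of reagent; the new carbinol centre forms unselectively, which is harmless because step 5 destroys it.

**Step 5**
Reactants: 11 (5R)-7-hydroxy-8-methyl-5-(prop-1-en-2-yl)non-8-en-2-one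
Product: 13 (4E,7R)-4-methyl-10-oxo-7-(prop-1-en-2-yl)undec-4-enal, via allyl vinyl ether 12 (not isolated)
Conditions: ethyl vinyl ether (excess), Hg(OAc)2 (10 mol%), reflux; evaporate; toluene, 140 °C, sealed tube
Reagents that add atoms: ethyl vinyl ether, C=COCC
Why: Transvinylation of the secondary allylic alcohol (mercury diacetate catalysis) and Claisen rearrangement through a chair transition state with the carbinol substituent equatorial should give the E-trisubstituted alkene and the aldehyde directly, leaving the ketone untouched.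

**Step 6**
Reactants: 14 methyl (triphenylphosphoranylidene)acetate; 15 5-bromo-2-methylpent-2-ene
Product: 17 methyl 6-methyl-2-(triphenylphosphoranylidene)hept-5-enoate, via phosphonium bromide 16 (not isolated)
Conditions: NaI (cat.), MeCN, reflux; then aq. NaOH, CH2Cl2, rt
Reagents that add atoms: none
Why: C-alkylation of the ester-stabilised ylide by the primary halide (SN2, helped by in situ Finkelstein exchange) gives the phosphonium salt, which hydroxide deprotonates to an isolable α-substituted stabilised ylide.

**Step 7**
Reactants: 13 (4E,7R)-4-methyl-10-oxo-7-(prop-1-en-2-yl)undec-4-enal; 17 methyl 6-methyl-2-(triphenylphosphoranylidene)hept-5-enoate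
Product: 18 methyl (2E,6E,9R)-6-methyl-2-(4-methylpent-3-en-1-yl)-12-oxo-9-(prop-1-en-2-yl)trideca-2,6-dienoate
Conditions: toluene, 90 °C
Reagents that add atoms: none
Why: Wittig olefination with an α-substituted ester-stabilised ylide reacts at the aldehyde only, not at the methyl ketone, and should give the E-enoate (ester trans to the incoming chain).

**Step 8**
Reactants: 18 methyl (2E,6E,9R)-6-methyl-2-(4-methylpent-3-en-1-yl)-12-oxo-9-(prop-1-en-2-yl)trideca-2,6-dienoate
Product: 20 (4R,6E,10E)-11-(methoxycarbonyl)-7,15-dimethyl-4-(prop-1-en-2-yl)hexadeca-6,10,14-trienoic acid, via tribromomethyl ketone 19 (not isolated)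
Conditions: NaOBr (preformed from Br2 and aq. NaOH), 1,4-dioxane/H2O, 0 °C; Na2SO3; then aq. HCl to pH 3
Reagents that add atoms: sodium hydroxide, [Na+].[OH-]
Why: Haloform reaction: exhaustive α-bromination of the methyl group under basic conditions and hydroxide cleavage of the tribromomethyl ketone; non-conjugated polyprenyl methyl ketones are known to tolerate these conditions, and the hindered conjugated methyl ester should hydrolyse only slowly at 0 °C.

**Step 9**
Reactants: 20 (4R,6E,10E)-11-(methoxycarbonyl)-7,15-dimethyl-4-(prop-1-en-2-yl)hexadeca-6,10,14-trienoic acid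
Product: 21 1,3-dioxoisoindolin-2-yl (4R,6E,10E)-11-(methoxycarbonyl)-7,15-dimethyl-4-(prop-1-en-2-yl)hexadeca-6,10,14-trienoate
Conditions: N-hydroxyphthalimide, DIC, DMAP (cat.), CH2Cl2, rt
Reagents that add atoms: N-hydroxyphthalimide, O=C1c2ccccc2C(=O)N1O
Why: Carbodiimide-mediated (Steglich-type) esterification of the only free carboxylic acid gives the redox-active ester without touching the conjugated methyl ester or the alkenes.

**Step 10**
Reactants: 21 redox-active ester (1 equiv); 7 methyl (E)-5-(furan-3-yl)-2-iodopent-2-enoate (1.5 equiv)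
Product: 22 dimethyl (2Z,5R,7E,11E)-2-[3-(furan-3-yl)propylidene]-8-methyl-12-(4-methylpent-3-en-1-yl)-5-(prop-1-en-2-yl)trideca-7,11-dienedioate
Conditions: NiCl2·6H2O (20 mol%), 2,2'-bipyridine (20 mol%), AgNO3 (0.3 equiv), DMF, Mg anode, carbon-foam cathode, undivided cell, constant current, rt
Reagents that add atoms: none
Why: Cathodic reduction converts divalent nickel/bipyridine into low-valent nickel, which inserts into the C(sp2)–I bond of 7 with retention, while single-electron reduction of the N-hydroxyphthalimide ester releases phthalimide anion, CO2 and the primary radical at the CH2 two carbons from the stereocentre; the alkenylnickel captures this radical and reductive elimination from trivalent nickel forms the CH2–Cα bond. The closest known reaction type is the nickel-electrocatalytic decarboxylative alkenylation of redox-active esters with alkenyl iodides at silver-nanoparticle-coated cathodes, which was developed for polyene terpenes. No ring is closed and no stereocentre is created: the existing centre is two carbons from the radical and cannot be affected, and the 2Z geometry is inherited from the iodide because oxidative addition and reductive elimination are stereoretentive. The step needs C–I activation in preference to the two enoates and the furan, capture of the radical before it rearranges, and no E/Z leakage. The α-ester alkenyl iodide is the most easily activated site in either partner, and the primary radical has only slow 3-exo and 4-exo cyclisation modes toward the isopropenyl and trisubstituted alkenes. Because both coupling carbons are electrophile-derived, no organometallic reagent that would attack the esters is required.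

**Step 11**
Reactants: 22 dimethyl ester
Product: 23 (2Z,5R,7E,11E)-2-[3-(furan-3-yl)propylidene]-8-methyl-12-(4-methylpent-3-en-1-yl)-5-(prop-1-en-2-yl)trideca-7,11-dienedioic acid (CNP0235727.2)
Conditions: LiOH·H2O (excess), THF/MeOH/H2O, 40 °C; then 1 M HCl to pH 3, 0 °C
Reagents that add atoms: lithium hydroxide, [Li+].[OH-]
Why: Saponification (acyl–oxygen cleavage) of both hindered conjugated methyl esters by hydroxide, which is not basic enough to deprotonate the γ-positions, so the Z-enoate geometry and the non-enolisable stereocentre should be preserved, and brief mild acidification spares the furan and the isopropenyl group.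

**Compound list**
1 | 3-(bromomethyl)furan | BrCc1ccoc1 | starting material
2 | propyne | CC#C | starting material
3 | 1,3-dilithiopropyne | [Li]CC#C[Li] | intermediate
4 | lithium 4-(furan-3-yl)but-1-yn-1-ide | [Li]C#CCCc1ccoc1 | intermediate
5 | methyl 5-(furan-3-yl)pent-2-ynoate | COC(=O)C#CCCc1ccoc1 | intermediate
6 | methyl (E)-5-(furan-3-yl)-2-(tributylstannyl)pent-2-enoate | COC(=O)/C(=C\CCc1ccoc1)[Sn](CCCC)(CCCC)CCCC | intermediate
7 | methyl (E)-5-(furan-3-yl)-2-iodopent-2-enoate | COC(=O)/C(I)=C\CCc1ccoc1 | intermediate
8 | (4R)-limonene 1,2-oxide, (4R)-1-methyl-4-(prop-1-en-2-yl)-7-oxabicyclo[4.1.0]heptane, cis/trans mixture | C=C(C)[C@@H]1CCC2(C)OC2C1 | starting material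
9 | (4R)-1-methyl-4-(prop-1-en-2-yl)cyclohexane-1,2-diol | C=C(C)[C@@H]1CCC(C)(O)C(O)C1 | intermediate
10 | (3R)-6-oxo-3-(prop-1-en-2-yl)heptanal | C=C(C)[C@@H](CC=O)CCC(C)=O | intermediate
11 | (5R)-7-hydroxy-8-methyl-5-(prop-1-en-2-yl)non-8-en-2-one, C7 epimers | C=C(C)[C@@H](CC(O)C(C)=C)CCC(C)=O | intermediate
12 | (5R)-7-(ethenyloxy)-8-methyl-5-(prop-1-en-2-yl)non-8-en-2-one | C=C(C)[C@@H](CC(OC=C)C(C)=C)CCC(C)=O | intermediate
13 | (4E,7R)-4-methyl-10-oxo-7-(prop-1-en-2-yl)undec-4-enal | C=C(C)[C@@H](C/C=C(\C)CCC=O)CCC(C)=O | intermediate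
14 | methyl (triphenylphosphoranylidene)acetate | COC(=O)C=P(c1ccccc1)(c1ccccc1)c1ccccc1 | starting material
15 | 5-bromo-2-methylpent-2-ene | CC(C)=CCCBr | starting material
16 | (1-methoxy-6-methyl-1-oxohept-5-en-2-yl)triphenylphosphonium bromide | COC(=O)C(CCC=C(C)C)[P+](c1ccccc1)(c1ccccc1)c1ccccc1.[Br-] | intermediate
17 | methyl 6-methyl-2-(triphenylphosphoranylidene)hept-5-enoate | COC(=O)C(CCC=C(C)C)=P(c1ccccc1)(c1ccccc1)c1ccccc1 | intermediate
18 | methyl (2E,6E,9R)-6-methyl-2-(4-methylpent-3-en-1-yl)-12-oxo-9-(prop-1-en-2-yl)trideca-2,6-dienoate | C=C(C)[C@@H](C/C=C(\C)CC/C=C(\CCC=C(C)C)C(=O)OC)CCC(C)=O | intermediate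
19 | methyl (2E,6E,9R)-13,13,13-tribromo-6-methyl-2-(4-methylpent-3-en-1-yl)-12-oxo-9-(prop-1-en-2-yl)trideca-2,6-dienoate | C=C(C)[C@@H](C/C=C(\C)CC/C=C(\CCC=C(C)C)C(=O)OC)CCC(=O)C(Br)(Br)Br | intermediate
20 | (4R,6E,10E)-11-(methoxycarbonyl)-7,15-dimethyl-4-(prop-1-en-2-yl)hexadeca-6,10,14-trienoic acid | C=C(C)[C@@H](C/C=C(\C)CC/C=C(\CCC=C(C)C)C(=O)OC)CCC(=O)O | intermediate
21 | 1,3-dioxoisoindolin-2-yl (4R,6E,10E)-11-(methoxycarbonyl)-7,15-dimethyl-4-(prop-1-en-2-yl)hexadeca-6,10,14-trienoate | C=C(C)[C@@H](C/C=C(\C)CC/C=C(\CCC=C(C)C)C(=O)OC)CCC(=O)ON1C(=O)c2ccccc2C1=O | intermediate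
22 | dimethyl (2Z,5R,7E,11E)-2-[3-(furan-3-yl)propylidene]-8-methyl-12-(4-methylpent-3-en-1-yl)-5-(prop-1-en-2-yl)trideca-7,11-dienedioate | C=C(C)[C@@H](C/C=C(\C)CC/C=C(\CCC=C(C)C)C(=O)OC)CC/C(=C/CCc1ccoc1)C(=O)OC | intermediate
23 | (2Z,5R,7E,11E)-2-[3-(furan-3-yl)propylidene]-8-methyl-12-(4-methylpent-3-en-1-yl)-5-(prop-1-en-2-yl)trideca-7,11-dienedioic acid | C=C(C)[C@@H](C/C=C(\C)CC/C=C(\CCC=C(C)C)C(=O)O)CC/C(=C/CCc1ccoc1)C(=O)O | target

**Step count.** Total: 11 steps. Longest linear sequence: 8 steps (8 → 23 through steps 3, 4, 5, 7, 8, 9, 10, 11).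

**Steps most likely to fail**

1. Step 10. What may go wrong: cathodic or nickel-mediated hydrodeiodination of the activated alkenyl iodide, E/Z scrambling through an oxygen-bound nickel allenoate, or 1,5-hydrogen transfer from the isopropenyl methyl group to the primary radical before capture. Fallback, setting out from 21 and returning at 22: light-driven decarboxylative iodination of the redox-active ester (LiI, PPh3 cat., blue light, acetone) would give the primary iodide methyl (2E,6E,9S)-11-iodo-6-methyl-2-(4-methylpent-3-en-1-yl)-9-(prop-1-en-2-yl)undeca-2,6-dienoate F1. Zinc insertion (Zn dust, LiCl, THF, 40 °C) would convert it into the ester-tolerant alkylzinc iodide F2. A Negishi coupling of F2 with 7 (Pd(OAc)2, SPhos, THF, rt), a two-electron pathway that is stereoretentive at the alkenyl carbon, would then give 22.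

2. Step 8. What may go wrong: electrophilic bromination of the trisubstituted alkenes by hypobromite, or premature saponification of the methyl ester. Fallback, setting out from 18 and returning at 20: kinetic enolisation at the methyl group (KN(SiMe3)2, THF, −78 °C) and hydroxylation with 2-(phenylsulfonyl)-3-phenyloxaziridine would give the α-hydroxy ketone methyl (2E,6E,9R)-13-hydroxy-6-methyl-2-(4-methylpent-3-en-1-yl)-12-oxo-9-(prop-1-en-2-yl)trideca-2,6-dienoate F3. Periodate cleavage of this ketol (NaIO4, THF/MeOH/H2O, rt) would give 20 without any electrophilic halogen.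

3. Step 1. What may go wrong: incomplete dimetalation of propyne, double alkylation, or allene formation in the one-flask sequence. Fallback, setting out from 1 and returning at 5: alkylation of lithiated 1-(trimethylsilyl)propyne (n-BuLi, THF, −78 °C) with 1 would give 3-[4-(trimethylsilyl)but-3-yn-1-yl]furan F4. Desilylation (K2CO3, MeOH, rt) would give 3-(but-3-yn-1-yl)furan F5. Deprotonation and acylation (n-BuLi, THF, −78 °C; ClCO2Me) would then give 5.

**Further compounds**
F1 | step 10 | methyl (2E,6E,9S)-11-iodo-6-methyl-2-(4-methylpent-3-en-1-yl)-9-(prop-1-en-2-yl)undeca-2,6-dienoate | C=C(C)[C@@H](C/C=C(\C)CC/C=C(\CCC=C(C)C)C(=O)OC)CCI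
F2 | step 10 | [(3S,5E,9E)-10-(methoxycarbonyl)-6,14-dimethyl-3-(prop-1-en-2-yl)pentadeca-5,9,13-trien-1-yl]zinc iodide | C=C(C)[C@@H](C/C=C(\C)CC/C=C(\CCC=C(C)C)C(=O)OC)CC[Zn]I
F3 | step 8 | methyl (2E,6E,9R)-13-hydroxy-6-methyl-2-(4-methylpent-3-en-1-yl)-12-oxo-9-(prop-1-en-2-yl)trideca-2,6-dienoate | C=C(C)[C@@H](C/C=C(\C)CC/C=C(\CCC=C(C)C)C(=O)OC)CCC(=O)CO
F4 | step 1 | 3-[4-(trimethylsilyl)but-3-yn-1-yl]furan | C[Si](C)(C)C#CCCc1ccoc1
F5 | step 1 | 3-(but-3-yn-1-yl)furan | C#CCCc1ccoc1
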